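**Strategy**

1. Retrosynthetic cuts, last to first: the C9–O angelate ester; the lactone bond O8–C12 together with the C12 and C15 oxidation levels; the ring bond C6–C7 (carbonyl-ene retron); and, as the strategic cut, the C5–C10 bond.
2. Enabling feature: quaternary C10 (methyl C14, vinyl C1=C2) sits next to C5, which carries the C4 isopropenyl-type unit and the C6 carbinol. C6–C5–C10–C1=C2 is therefore a γ,δ-unsaturated acid that maps onto an allylic 3-methylbut-2-enoate, and the oxygenated C9 beside C10 can relay chirality from a sugar.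
3. Forward order: D-erythronolactone acetonide supplies C10–C9–C8–C7; the isobutenyl group (C11–C13) and a Z allylic alcohol (C1, C2, C14) are attached; the senecioate (C3–C6, C15) is rearranged while the chain is acyclic; the cyclohexane C5–C6–C7–C8–C9–C10 is closed at C6–C7; the lactone ring (O8–C12) is closed last, before the angelate goes on.
4. Stereochemistry: C8 and C9 from D-erythrose; C10 and C5 from the chair rearrangement with facial relay from C9; C7 from the chair ene closure under allylic strain; C6 from equatorial hydride delivery to the ketone; the Z angelate from purchased angelic acid.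

Key step: step 10

Remark: atoms carry elemane numbers (C10 quaternary with methyl C14 and vinyl C1=C2; C5 with C4(=C3)–C15; C7 with C11(=C13)–C12); β is the ring face that carries C14, α the opposite face.

**Route**

Step 1
Reactants: 1 2,3-O-isopropylidene-D-erythronolactone
Product: 2 (4R,5R)-5-(hydroxymethyl)-N-methoxy-N,2,2-trimethyl-1,3-dioxolane-4-carboxamide
Conditions: MeNH(OMe)·HCl, AlMe3, CH2Cl2, 0 °C → 23 °C
Reagents that add atoms: N,O-dimethylhydroxylamine hydrochloride, CNOC.Cl
Why: Aluminium-amide aminolysis of a lactone (Weinreb amide formation) should open the ring at the acyl carbon only, which differentiates the future C10 from the freed primary alcohol at the future C7 without touching either stereocentre.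

Step 2
Reactants: 2 (4R,5R)-5-(hydroxymethyl)-N-methoxy-N,2,2-trimethyl-1,3-dioxolane-4-carboxamide
Product: 3 (4R,5S)-5-formyl-N-methoxy-N,2,2-trimethyl-1,3-dioxolane-4-carboxamide
Conditions: Dess–Martin periodinane, NaHCO3, CH2Cl2, 0 °C → 23 °C
Reagents that add atoms: none
Why: Buffered Dess–Martin oxidation of a primary alcohol is neutral and fast, so the α-alkoxy aldehyde should form without epimerisation of the cis-dioxolane centre.

Step 3
Reactants: 3 (4R,5S)-5-formyl-N-methoxy-N,2,2-trimethyl-1,3-dioxolane-4-carboxamide; 4 isopropyltriphenylphosphonium iodide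
Product: 6 (4R,5R)-N-methoxy-N,2,2-trimethyl-5-(2-methylprop-1-en-1-yl)-1,3-dioxolane-4-carboxamide, via isopropylidenetriphenylphosphorane 5 (not isolated)
Conditions: 4, n-BuLi, THF, 0 °C; then 3, −78 °C → 0 °C
Reagents that add atoms: isopropyltriphenylphosphonium iodide (4), CC(C)[P+](c1ccccc1)(c1ccccc1)c1ccccc1.[I-]
Why: Wittig olefination by a non-stabilised ylide is far faster at the aldehyde than at the Weinreb amide at −78 °C and should install C11–C13 as the isobutenyl group before the α-centre can epimerise.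

Step 4
Reactants: 6 (4R,5R)-N-methoxy-N,2,2-trimethyl-5-(2-methylprop-1-en-1-yl)-1,3-dioxolane-4-carboxamide
Product: 7 (4R,5R)-2,2-dimethyl-5-(2-methylprop-1-en-1-yl)-1,3-dioxolane-4-carbaldehyde
Conditions: i-Bu2AlH, THF, −78 °C; aq. KNaC4H4O6 (tartrate)
Reagents that add atoms: none
Why: Hydride reduction of a Weinreb amide stops at the chelated tetrahedral intermediate, so the C10 aldehyde should be released only on work-up, without over-reduction or epimerisation.

Step 5
Reactants: 7 (4R,5R)-2,2-dimethyl-5-(2-methylprop-1-en-1-yl)-1,3-dioxolane-4-carbaldehyde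
Product: 8 (4S,5R)-4-(2,2-dibromoethenyl)-2,2-dimethyl-5-(2-methylprop-1-en-1-yl)-1,3-dioxolane
Conditions: CBr4, PPh3, Zn dust, CH2Cl2, 23 °C (ylide preformed); then 7, 0 °C
Reagents that add atoms: carbon tetrabromide, BrC(Br)(Br)Br
Why: The first stage of the Corey–Fuchs homologation (Wittig-type dibromo-olefination) needs no added base, so the cis-configured α-alkoxy aldehyde should give the dibromoalkene carrying C1 with both dioxolane centres intact.

Step 6
Reactants: 8 (4S,5R)-4-(2,2-dibromoethenyl)-2,2-dimethyl-5-(2-methylprop-1-en-1-yl)-1,3-dioxolane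
Product: 10 methyl 3-[(4S,5R)-2,2-dimethyl-5-(2-methylprop-1-en-1-yl)-1,3-dioxolan-4-yl]prop-2-ynoate, via lithium acetylide 9 (not isolated)
Conditions: n-BuLi (2.1 equiv), THF, −78 °C; then ClCO2Me, −78 °C → 0 °C
Reagents that add atoms: methyl chloroformate, COC(=O)Cl
Why: The second stage of the Corey–Fuchs sequence (elimination and bromine–lithium exchange to the acetylide) followed by C-acylation with a chloroformate should give the ynoate, which now carries C2, in one flask.

Step 7
Reactants: 10 methyl 3-[(4S,5R)-2,2-dimethyl-5-(2-methylprop-1-en-1-yl)-1,3-dioxolan-4-yl]prop-2-ynoate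
Product: 12 methyl (2Z)-3-[(4S,5R)-2,2-dimethyl-5-(2-methylprop-1-en-1-yl)-1,3-dioxolan-4-yl]but-2-enoate, via lithium alkenyl(methyl)cuprate 11 (not isolated)
Conditions: Me2CuLi (from CuI and MeLi), THF, −78 °C; MeOH then aq. NH4Cl at −78 °C
Reagents that add atoms: lithium dimethylcuprate, [Li+].C[Cu-]C
Why: syn-Carbocupration of an ynoate puts the methyl group (C14) and copper on the same side, and protonation at −78 °C before the alkenylcopper can isomerise should give the enoate with the dioxolane cis to the ester.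

Step 8
Reactants: 12 methyl (2Z)-3-[(4S,5R)-2,2-dimethyl-5-(2-methylprop-1-en-1-yl)-1,3-dioxolan-4-yl]but-2-enoate
Product: 13 (2Z)-3-[(4S,5R)-2,2-dimethyl-5-(2-methylprop-1-en-1-yl)-1,3-dioxolan-4-yl]but-2-en-1-ol
Conditions: i-Bu2AlH (2.2 equiv), CH2Cl2, −78 °C; aq. KNaC4H4O6 (tartrate)
Reagents that add atoms: none
Why: 1,2-Reduction of an enoate by an aluminium hydride should give the Z allylic alcohol with the alkene geometry retained, and the neutral work-up avoids acid-induced butenolide formation.

Step 9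
Reactants: 13 (2Z)-3-[(4S,5R)-2,2-dimethyl-5-(2-methylprop-1-en-1-yl)-1,3-dioxolan-4-yl]but-2-en-1-ol; 14 3-methylbut-2-enoyl chloride
Product: 15 (2Z)-3-[(4S,5R)-2,2-dimethyl-5-(2-methylprop-1-en-1-yl)-1,3-dioxolan-4-yl]but-2-en-1-yl 3-methylbut-2-enoate
Conditions: pyridine, DMAP (cat.), CH2Cl2, 0 °C
Reagents that add atoms: 3-methylbut-2-enoyl chloride (14), CC(C)=CC(=O)Cl
Why: Nucleophile-catalysed O-acylation of a primary allylic alcohol should be clean, and any β,γ-unsaturated ester formed through the vinylketene is tolerable because it gives the same dienolate in the next step.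

Step 10
Reactants: 15 (2Z)-3-[(4S,5R)-2,2-dimethyl-5-(2-methylprop-1-en-1-yl)-1,3-dioxolan-4-yl]but-2-en-1-yl 3-methylbut-2-enoate
Product: 19 (2S,3S)-3-[(4S,5R)-2,2-dimethyl-5-(2-methylprop-1-en-1-yl)-1,3-dioxolan-4-yl]-3-methyl-2-(prop-1-en-2-yl)pent-4-enoic acid, via lithium dienolate 16 (not isolated), via silyl ketene acetal 17 (not isolated), via trimethylsilyl ester 18 (not isolated)
Conditions: LiN(i-Pr)2, THF, −78 °C; Me3SiCl, −78 °C → 23 °C, then 45 °C; dilute aq. citric acid
Reagents that add atoms: none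
Why: γ-Deprotonation of the s-cis senecioate gives the dienolate with O–Li cis to the isopropenyl group, O-silylation fixes that geometry, and the silyl ketene acetal undergoes a concerted [3,3]-sigmatropic shift in which the C5–C10 bond forms and the allylic C2–O bond breaks, the closest known reaction type being the Ireland–Claisen rearrangement of allylic 3-methylbut-2-enoates through their silyl dienol ethers. No ring is closed in this step, and the acyclic product holds all fifteen skeletal carbons. The relative configuration of C5 and C10 follows from the chair transition state, in which the isopropenyl group and C14 are pseudo-equatorial and the Z-placed dioxolane is pseudo-axial. The absolute configuration of C10 is relayed from C9: allylic 1,3-strain in the Z alkene holds C9–H in the alkene plane, so one face of C10 is flanked by the ring oxygen O9 and the other by C8 with its cis isobutenyl group, and the ketene acetal carbon should bond on the open O9 face. The step thus needs chair over boat and O9 face over C8 face; the first is secured by the acyclic Z-trisubstituted allyl unit, the second by the steric shielding of the cis-disubstituted dioxolane, which must override the weaker electronic preference for bonding anti to the C9–O bond.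

Step 11
Reactants: 19 (2S,3S)-3-[(4S,5R)-2,2-dimethyl-5-(2-methylprop-1-en-1-yl)-1,3-dioxolan-4-yl]-3-methyl-2-(prop-1-en-2-yl)pent-4-enoic acid
Product: 20 (2S,3S)-3-[(4S,5R)-2,2-dimethyl-5-(2-methylprop-1-en-1-yl)-1,3-dioxolan-4-yl]-3-methyl-2-(prop-1-en-2-yl)pent-4-en-1-ol
Conditions: LiAlH4, THF, 0 °C → 65 °C
Reagents that add atoms: none
Why: Hydride reduction of the carboxylic acid to the primary alcohol passes through no enolisable carbonyl intermediate, so the C5 centre next to the isopropenyl group should be preserved.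

Step 12
Reactants: 20 (2S,3S)-3-[(4S,5R)-2,2-dimethyl-5-(2-methylprop-1-en-1-yl)-1,3-dioxolan-4-yl]-3-methyl-2-(prop-1-en-2-yl)pent-4-en-1-ol
Product: 21 (2S,3S)-3-[(4S,5R)-2,2-dimethyl-5-(2-methylprop-1-en-1-yl)-1,3-dioxolan-4-yl]-3-methyl-2-(prop-1-en-2-yl)pent-4-enal
Conditions: Dess–Martin periodinane, NaHCO3, CH2Cl2, 0 °C; used at once
Reagents that add atoms: none
Why: Buffered Dess–Martin oxidation should give the α-isopropenyl aldehyde under neutral, cold conditions, so that it neither epimerises at C5 nor moves its double bond into conjugation.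

Step 13
Reactants: 21 (2S,3S)-3-[(4S,5R)-2,2-dimethyl-5-(2-methylprop-1-en-1-yl)-1,3-dioxolan-4-yl]-3-methyl-2-(prop-1-en-2-yl)pent-4-enal
Product: 22 8α,9α-(isopropylidenedioxy)elema-1,3,11-trien-6α-ol
Conditions: Me2AlCl (1.5 equiv), CH2Cl2, −78 °C → −40 °C; aq. NaHCO3
Reagents that add atoms: none
Why: A Lewis-acid-promoted intramolecular carbonyl-ene reaction of the citronellal-to-isopulegol kind should close the six-membered ring at C6–C7 through a chair in which allylic 1,3-strain keeps C8–H in the plane of the C7=C11 alkene, setting the C7 isopropenyl group equatorial (β, trans to O8) and the C6 hydroxyl equatorial (α), the latter being of no consequence because it is oxidised next.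

Step 14
Reactants: 22 8α,9α-(isopropylidenedioxy)elema-1,3,11-trien-6α-ol
Product: 23 8α,9α-(isopropylidenedioxy)elema-1,3,11-trien-6-one
Conditions: Dess–Martin periodinane, pyridine, CH2Cl2, 0 °C → 23 °C
Reagents that add atoms: none
Why: Buffered Dess–Martin oxidation of the secondary alcohol (either C6 epimer) should give the ketone without enolisation, leaving both flanking isopropenyl groups equatorial and out of conjugation.

Step 15
Reactants: 23 8α,9α-(isopropylidenedioxy)elema-1,3,11-trien-6-one
Product: 24 8α,9α-(isopropylidenedioxy)elema-1,3,11-trien-6β-ol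
Conditions: LiBH(s-Bu)3, THF, −78 °C; aq. NH4Cl
Reagents that add atoms: none
Why: In this diastereoselective ketone reduction the bulky trialkylborohydride should deliver hydride along the equatorial trajectory, the axial approach on the β face being blocked by the axial C14 methyl group, so the axial 6β-alcohol cis to both neighbouring side chains should result.

Step 16
Reactants: 24 8α,9α-(isopropylidenedioxy)elema-1,3,11-trien-6β-ol
Product: 25 6β-(tert-butyldimethylsilyloxy)-8α,9α-(isopropylidenedioxy)elema-1,3,11-triene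
Conditions: t-BuMe2SiOTf, 2,6-lutidine, CH2Cl2, −78 °C → 0 °C
Reagents that add atoms: tert-butyldimethylsilyl trifluoromethanesulfonate, CC(C)(C)[Si](C)(C)OS(=O)(=O)C(F)(F)F
Why: Silylation with a silyl triflate and a hindered pyridine base is the standard protection of a hindered axial secondary alcohol, and the ether keeps O6 out of lactol formation in the later oxidation.

Step 17
Reactants: 25 6β-(tert-butyldimethylsilyloxy)-8α,9α-(isopropylidenedioxy)elema-1,3,11-triene
Product: 26 6β-(tert-butyldimethylsilyloxy)elema-1,3,11-triene-8α,9α-diol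
Conditions: AcOH/H2O (4:1), 45 °C
Reagents that add atoms: none
Why: Acid-catalysed hydrolysis of the cyclic acetal should free the 8,9-diol, while the hindered secondary silyl ether between two branched carbons should survive the weak acid.

Step 18
Reactants: 26 6β-(tert-butyldimethylsilyloxy)elema-1,3,11-triene-8α,9α-diol
Product: 27 6β-(tert-butyldimethylsilyloxy)elema-1,3,11(13)-triene-8α,9α,12,15-tetraol
Conditions: SeO2 (0.5 equiv), t-BuOOH (4 equiv), CH2Cl2, 23 °C
Reagents that add atoms: selenium dioxide, O=[Se]=O; tert-butyl hydroperoxide, CC(C)(C)OO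
Why: Selenium dioxide allylic oxidation (ene reaction then [2,3]-shift) of a 1,1-disubstituted alkene attacks the methyl group in preference to the tertiary ring C–H, so both isopropenyl groups should be hydroxylated (C12 and C15) while the vinyl group, which has no allylic hydrogen, is left.

Step 19
Reactants: 27 6β-(tert-butyldimethylsilyloxy)elema-1,3,11(13)-triene-8α,9α,12,15-tetraol
Product: 29 6β-(tert-butyldimethylsilyloxy)-9α-hydroxy-15-oxoelema-1,3,11(13)-trien-12,8α-olide, via lactol 28 (not isolated)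
Conditions: TEMPO (0.2 equiv), PhI(OAc)2 (3.5 equiv), CH2Cl2, 23 °C
Reagents that add atoms: none
Why: In this oxidative lactonisation of a 1,4-diol the oxoammonium oxidant is selective for primary over secondary alcohols, so C15 should go to the enal and C12 to the aldehyde, which the equatorial O8 traps as the five-membered lactol that is oxidised on to the trans-fused α-methylene lactone while the hindered axial 9-hydroxyl stays free.

Step 20
Reactants: 29 6β-(tert-butyldimethylsilyloxy)-9α-hydroxy-15-oxoelema-1,3,11(13)-trien-12,8α-olide; 30 angelic acid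
Product: 32 9α-angeloyloxy-6β-(tert-butyldimethylsilyloxy)-15-oxoelema-1,3,11(13)-trien-12,8α-olide, via angelic 2,4,6-trichlorobenzoic anhydride 31 (not isolated)
Conditions: 30, 2,4,6-Cl3C6H2COCl, Et3N, toluene, 23 °C; then 29, 80 °C
Reagents that add atoms: angelic acid (30), C/C=C(/C)C(=O)O
Why: Yamaguchi esterification through the mixed anhydride acylates hindered secondary alcohols at the less hindered angeloyl carbonyl, and omitting a nucleophilic catalyst should keep the Z angelate from isomerising to the tiglate.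

Step 21
Reactants: 32 9α-angeloyloxy-6β-(tert-butyldimethylsilyloxy)-15-oxoelema-1,3,11(13)-trien-12,8α-olide
Product: 33 9α-angeloyloxy-6β-hydroxy-15-oxoelema-1,3,11(13)-trien-12,8α-olide (CNP0320538.1)
Conditions: HF·pyridine, pyridine, THF, 0 °C → 23 °C
Reagents that add atoms: none
Why: Buffered fluoride-mediated desilylation should cleave the silyl ether without touching the enal, the α-methylene lactone or the angelate, which completes the target.

**Compound list**

1 | 2,3-O-isopropylidene-D-erythronolactone, (3aR,6aR)-2,2-dimethyldihydrofuro[3,4-d][1,3]dioxol-4(3aH)-one | O=C1OC[C@H]2OC(C)(C)O[C@@H]12 | starting material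
2 | (4R,5R)-5-(hydroxymethyl)-N-methoxy-N,2,2-trimethyl-1,3-dioxolane-4-carboxamide | CON(C)C(=O)[C@@H]1OC(C)(C)O[C@@H]1CO | intermediate
3 | (4R,5S)-5-formyl-N-methoxy-N,2,2-trimethyl-1,3-dioxolane-4-carboxamide | CON(C)C(=O)[C@@H]1OC(C)(C)O[C@@H]1C=O | intermediate
4 | isopropyltriphenylphosphonium iodide | CC(C)[P+](c1ccccc1)(c1ccccc1)c1ccccc1.[I-] | starting material
5 | isopropylidenetriphenylphosphorane (not isolated) | CC(C)=P(c1ccccc1)(c1ccccc1)c1ccccc1 | intermediate
6 | (4R,5R)-N-methoxy-N,2,2-trimethyl-5-(2-methylprop-1-en-1-yl)-1,3-dioxolane-4-carboxamide | CON(C)C(=O)[C@@H]1OC(C)(C)O[C@@H]1C=C(C)C | intermediate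
7 | (4R,5R)-2,2-dimethyl-5-(2-methylprop-1-en-1-yl)-1,3-dioxolane-4-carbaldehyde | O=C[C@@H]1OC(C)(C)O[C@@H]1C=C(C)C | intermediate
8 | (4S,5R)-4-(2,2-dibromoethenyl)-2,2-dimethyl-5-(2-methylprop-1-en-1-yl)-1,3-dioxolane | BrC(Br)=C[C@@H]1OC(C)(C)O[C@@H]1C=C(C)C | intermediate
9 | lithium acetylide of the (4S,5R)-4-ethynyl dioxolane (not isolated) | [Li]C#C[C@@H]1OC(C)(C)O[C@@H]1C=C(C)C | intermediate
10 | methyl 3-[(4S,5R)-2,2-dimethyl-5-(2-methylprop-1-en-1-yl)-1,3-dioxolan-4-yl]prop-2-ynoate | COC(=O)C#C[C@@H]1OC(C)(C)O[C@@H]1C=C(C)C | intermediate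
11 | lithium alkenyl(methyl)cuprate from syn-carbocupration of 10, copper cis to the new methyl (not isolated) | [Li+].C[Cu-]/C(C(=O)OC)=C(\C)[C@@H]1OC(C)(C)O[C@@H]1C=C(C)C | intermediate
12 | methyl (2Z)-3-[(4S,5R)-2,2-dimethyl-5-(2-methylprop-1-en-1-yl)-1,3-dioxolan-4-yl]but-2-enoate | COC(=O)/C=C(C)\[C@@H]1OC(C)(C)O[C@@H]1C=C(C)C | intermediate
13 | (2Z)-3-[(4S,5R)-2,2-dimethyl-5-(2-methylprop-1-en-1-yl)-1,3-dioxolan-4-yl]but-2-en-1-ol | OC/C=C(C)\[C@@H]1OC(C)(C)O[C@@H]1C=C(C)C | intermediate
14 | 3-methylbut-2-enoyl chloride (senecioyl chloride) | CC(C)=CC(=O)Cl | starting material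
15 | (2Z)-3-[(4S,5R)-2,2-dimethyl-5-(2-methylprop-1-en-1-yl)-1,3-dioxolan-4-yl]but-2-en-1-yl 3-methylbut-2-enoate | CC(C)=CC(=O)OC/C=C(C)\[C@@H]1OC(C)(C)O[C@@H]1C=C(C)C | intermediate
16 | lithium dienolate of 15, O–Li cis to the isopropenyl group (not isolated) | C=C(C)/C=C(\O[Li])OC/C=C(C)\[C@@H]1OC(C)(C)O[C@@H]1C=C(C)C | intermediate
17 | trimethylsilyl ketene acetal of 15, O–Si cis to the isopropenyl group (not isolated) | C=C(C)/C=C(\O[Si](C)(C)C)OC/C=C(C)\[C@@H]1OC(C)(C)O[C@@H]1C=C(C)C | intermediate
18 | trimethylsilyl ester of acid 19 (not isolated) | C[Si](C)(C)OC(=O)[C@@H](C(C)=C)[C@](C)(C=C)[C@@H]1OC(C)(C)O[C@@H]1C=C(C)C | intermediate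
19 | (2S,3S)-3-[(4S,5R)-2,2-dimethyl-5-(2-methylprop-1-en-1-yl)-1,3-dioxolan-4-yl]-3-methyl-2-(prop-1-en-2-yl)pent-4-enoic acid | OC(=O)[C@@H](C(C)=C)[C@](C)(C=C)[C@@H]1OC(C)(C)O[C@@H]1C=C(C)C | intermediate
20 | (2S,3S)-3-[(4S,5R)-2,2-dimethyl-5-(2-methylprop-1-en-1-yl)-1,3-dioxolan-4-yl]-3-methyl-2-(prop-1-en-2-yl)pent-4-en-1-ol | OC[C@@H](C(C)=C)[C@](C)(C=C)[C@@H]1OC(C)(C)O[C@@H]1C=C(C)C | intermediate
21 | (2S,3S)-3-[(4S,5R)-2,2-dimethyl-5-(2-methylprop-1-en-1-yl)-1,3-dioxolan-4-yl]-3-methyl-2-(prop-1-en-2-yl)pent-4-enal | O=C[C@@H](C(C)=C)[C@](C)(C=C)[C@@H]1OC(C)(C)O[C@@H]1C=C(C)C | intermediate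
22 | 8α,9α-(isopropylidenedioxy)elema-1,3,11-trien-6α-ol (cyclohexane; C10 β-methyl and α-vinyl; β-isopropenyl at C5 and C7; cis-acetonide on the α-oxygens at C8 and C9; equatorial 6α-OH) | C=C[C@]1(C)[C@@H]2OC(C)(C)O[C@@H]2[C@@H](C(C)=C)[C@H](O)[C@H]1C(C)=C | intermediate
23 | 8α,9α-(isopropylidenedioxy)elema-1,3,11-trien-6-one | C=C[C@]1(C)[C@@H]2OC(C)(C)O[C@@H]2[C@@H](C(C)=C)C(=O)[C@H]1C(C)=C | intermediate
24 | 8α,9α-(isopropylidenedioxy)elema-1,3,11-trien-6β-ol (axial 6-OH) | C=C[C@]1(C)[C@@H]2OC(C)(C)O[C@@H]2[C@@H](C(C)=C)[C@@H](O)[C@H]1C(C)=C | intermediate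
25 | 6β-(tert-butyldimethylsilyloxy)-8α,9α-(isopropylidenedioxy)elema-1,3,11-triene | C=C[C@]1(C)[C@@H]2OC(C)(C)O[C@@H]2[C@@H](C(C)=C)[C@@H](O[Si](C)(C)C(C)(C)C)[C@H]1C(C)=C | intermediate
26 | 6β-(tert-butyldimethylsilyloxy)elema-1,3,11-triene-8α,9α-diol | C=C[C@]1(C)[C@H](O)[C@H](O)[C@@H](C(C)=C)[C@@H](O[Si](C)(C)C(C)(C)C)[C@H]1C(C)=C | intermediate
27 | 6β-(tert-butyldimethylsilyloxy)elema-1,3,11(13)-triene-8α,9α,12,15-tetraol | C=C[C@]1(C)[C@H](O)[C@H](O)[C@@H](C(=C)CO)[C@@H](O[Si](C)(C)C(C)(C)C)[C@H]1C(=C)CO | intermediate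
28 | 8α,12-epoxy-6β-(tert-butyldimethylsilyloxy)-9α,12-dihydroxyelema-1,3,11(13)-trien-15-al (lactol, either configuration at C12; not isolated) | C=C[C@]1(C)[C@H](O)[C@@H]2OC(O)C(=C)[C@H]2[C@@H](O[Si](C)(C)C(C)(C)C)[C@H]1C(=C)C=O | intermediate
29 | 6β-(tert-butyldimethylsilyloxy)-9α-hydroxy-15-oxoelema-1,3,11(13)-trien-12,8α-olide | C=C[C@]1(C)[C@H](O)[C@@H]2OC(=O)C(=C)[C@H]2[C@@H](O[Si](C)(C)C(C)(C)C)[C@H]1C(=C)C=O | intermediate
30 | angelic acid, (2Z)-2-methylbut-2-enoic acid | C/C=C(/C)C(=O)O | starting material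
31 | angelic 2,4,6-trichlorobenzoic anhydride (not isolated) | C/C=C(/C)C(=O)OC(=O)c1c(Cl)cc(Cl)cc1Cl | intermediate
32 | 9α-angeloyloxy-6β-(tert-butyldimethylsilyloxy)-15-oxoelema-1,3,11(13)-trien-12,8α-olide | C=C[C@]1(C)[C@H](OC(=O)/C(C)=C\C)[C@@H]2OC(=O)C(=C)[C@H]2[C@@H](O[Si](C)(C)C(C)(C)C)[C@H]1C(=C)C=O | intermediate
33 | CNP0320538.1, (3aS,4S,5R,6S,7S,7aR)-6-ethenyl-4-hydroxy-6-methyl-3-methylidene-2-oxo-5-(3-oxoprop-1-en-2-yl)octahydro-1-benzofuran-7-yl (2Z)-2-methylbut-2-enoate | C=C[C@]1(C)[C@H](OC(=O)/C(C)=C\C)[C@@H]2OC(=O)C(=C)[C@H]2[C@@H](O)[C@H]1C(=C)C=O | target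

**Step count**

Total: 21 steps. Longest linear sequence: 21 steps, from compound 1 (compounds 4, 14 and 30 are purchased and enter directly).

**Steps most likely to fail**

1. Step 10. What may go wrong: bond formation on the C8 face of the allyl terminus (anti to the C9–O bond) instead of the O9 face, a boat pathway that inverts C5, or loss of the dienolate to the vinylketene before silylation.
Fallback (sets out from 12, returns at 20): C9 is made to control C10 through a ring instead of through a conformational preference, and the roles of the carbons change. The ester carbon and α-carbon of 12 become C6 and C5, and the vinyl group is brought in as C1=C2.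
Aqueous acetic acid (AcOH/H2O, 40 °C) removes the acetonide of 12 and O9 closes onto the Z ester to give (5S)-5-[(1R)-1-hydroxy-3-methylbut-2-en-1-yl]-4-methylfuran-2(5H)-one F1. Acylation (t-BuCOCl, pyridine) gives its pivalate F2. Conjugate addition of a vinyl cuprate (CH2=CHMgBr, CuBr·SMe2, Me3SiCl, THF, −78 °C) should occur trans to the C8 side chain, which is the required C10 configuration, and give the 4-ethenyl-4-methyl lactone F3. The lithium enolate (LiN(i-Pr)2, THF, −78 °C) is added to acetone to give the tertiary aldol F4. This is dehydrated through its mesylate F5 (MsCl, Et3N, then DBU) to the conjugated isopropylidene lactone F6. Deconjugation (LiN(i-Pr)2, THF, −78 °C, then AcOH) should protonate the dienolate on the face of the vinyl group and H9, away from C14 and the C8 chain, and give the α-isopropenyl lactone F7 with the required C5 configuration. LiAlH4 (THF, 0 °C) reduces the lactone and cleaves the pivalate to the triol F8. Acetonide formation on the cis-8,9-diol (2,2-dimethoxypropane, PPTS, acetone) returns 20.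

2. Step 18. What may go wrong: incomplete or unselective double allylic oxidation, with attack at the tertiary ring C–H, over-oxidation, or retention of selenium by the free diol.
Fallback (sets out from 25, returns at 27): the oxygen is introduced by chlorination and substitution instead of a selenium ene reaction. Ene-type chlorination of both isopropenyl groups of 25 with hypochlorous acid made in situ (NaOCl, CeCl3·7H2O, CH2Cl2/H2O, 0 °C) gives the bis(allylic chloride) F9. Displacement with KOAc (18-crown-6, MeCN, 60 °C) gives the diacetate F10. Methanolysis (K2CO3, MeOH, 0 °C) gives the acetonide-protected 12,15-diol F11. Acetonide hydrolysis under the conditions of step 17 returns 27.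

3. Step 20. What may go wrong: slow acylation of the axial, neopentyl-type C9 hydroxyl, with Z-to-E isomerisation of the angeloyl group or conjugate addition to the enal and methylene lactone under the forcing conditions then needed.
Fallback (sets out from 27, returns at 32): the ester is installed before the electrophilic enal and lactone exist, so that the C9 alkoxide itself can be acylated. Compound 27 is silylated at the two primary allylic hydroxyls and the equatorial 8-hydroxyl (Et3SiCl, imidazole, DMF, 0 °C) to give the tris(triethylsilyl) ether F12, the hindered axial 9-hydroxyl staying free. Its lithium alkoxide (LiN(SiMe3)2, THF, −78 °C) is acylated with purchased angelic anhydride to give the 9-angelate F13. The three triethylsilyl ethers are cleaved in the presence of the hindered tert-butyldimethylsilyl ether (HF·pyridine, pyridine, THF, 0 °C) to give the 8,12,15-triol F14. Oxidative lactonisation under the conditions of step 19 (TEMPO, PhI(OAc)2) then gives 32 directly.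

**Further compounds**

F1 | step 10 | (5S)-5-[(1R)-1-hydroxy-3-methylbut-2-en-1-yl]-4-methylfuran-2(5H)-one | O=C1C=C(C)[C@H](O1)[C@H](O)C=C(C)C
F2 | step 10 | pivalate of F1 | O=C1C=C(C)[C@H](O1)[C@H](OC(=O)C(C)(C)C)C=C(C)C
F3 | step 10 | 4-ethenyl-4-methyl γ-lactone, vinyl trans to the C8 side chain | O=C1C[C@](C)(C=C)[C@H](O1)[C@H](OC(=O)C(C)(C)C)C=C(C)C
F4 | step 10 | acetone aldol of F3 (3-(2-hydroxypropan-2-yl) lactone, C5 configuration of no consequence) | O=C1C(C(C)(C)O)[C@](C)(C=C)[C@H](O1)[C@H](OC(=O)C(C)(C)C)C=C(C)C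
F5 | step 10 | mesylate of F4 (not isolated) | O=C1C(C(C)(C)OS(C)(=O)=O)[C@](C)(C=C)[C@H](O1)[C@H](OC(=O)C(C)(C)C)C=C(C)C
F6 | step 10 | 3-isopropylidene lactone | O=C1C(=C(C)C)[C@](C)(C=C)[C@H](O1)[C@H](OC(=O)C(C)(C)C)C=C(C)C
F7 | step 10 | 3-isopropenyl lactone, isopropenyl cis to the C4 methyl | O=C1[C@@H](C(C)=C)[C@](C)(C=C)[C@H](O1)[C@H](OC(=O)C(C)(C)C)C=C(C)C
F8 | step 10 | triol corresponding to 20 without the acetonide | OC[C@@H](C(C)=C)[C@](C)(C=C)[C@H](O)[C@H](O)C=C(C)C
F9 | step 18 | 12,15-dichloro derivative of 25 (bis(allylic chloride)) | C=C[C@]1(C)[C@@H]2OC(C)(C)O[C@@H]2[C@@H](C(=C)CCl)[C@@H](O[Si](C)(C)C(C)(C)C)[C@H]1C(=C)CCl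
F10 | step 18 | 12,15-diacetoxy derivative of 25 | C=C[C@]1(C)[C@@H]2OC(C)(C)O[C@@H]2[C@@H](C(=C)COC(C)=O)[C@@H](O[Si](C)(C)C(C)(C)C)[C@H]1C(=C)COC(C)=O
F11 | step 18 | 12,15-dihydroxy derivative of 25 (acetonide of 27) | C=C[C@]1(C)[C@@H]2OC(C)(C)O[C@@H]2[C@@H](C(=C)CO)[C@@H](O[Si](C)(C)C(C)(C)C)[C@H]1C(=C)CO
F12 | step 20 | 8,12,15-tris(triethylsilyl) ether of 27, free 9α-hydroxyl | C=C[C@]1(C)[C@H](O)[C@H](O[Si](CC)(CC)CC)[C@@H](C(=C)CO[Si](CC)(CC)CC)[C@@H](O[Si](C)(C)C(C)(C)C)[C@H]1C(=C)CO[Si](CC)(CC)CC
F13 | step 20 | 9α-angelate of F12 | C=C[C@]1(C)[C@H](OC(=O)/C(C)=C\C)[C@H](O[Si](CC)(CC)CC)[C@@H](C(=C)CO[Si](CC)(CC)CC)[C@@H](O[Si](C)(C)C(C)(C)C)[C@H]1C(=C)CO[Si](CC)(CC)CC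
F14 | step 20 | 9α-angeloyloxy-6β-(tert-butyldimethylsilyloxy)elema-1,3,11(13)-triene-8α,12,15-triol | C=C[C@]1(C)[C@H](OC(=O)/C(C)=C\C)[C@H](O)[C@@H](C(=C)CO)[C@@H](O[Si](C)(C)C(C)(C)C)[C@H]1C(=C)CO
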